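Substrate plus target holds at the charge in the dawn run of this flask, 99.6% at 6.00 min, and nearly all target sits as idle adduct.

common to all: substrate 0.043 M; free catalyst 43 µM
- dawn: reagent 0.086 M; the very flask that is asked about, followed so far
- flask: reagent 0.0860 M; time 20 min

dawn run (percent of the substrate charged)

| time / min | target / % | substrate / % | idle adduct / % |
|---|---|---|---|
| 0.500 | 0.9 | 99.4 | 1.0 |
| 0.667 | 1.1 | 98.5 | 1.9 |
| 1.00 | 2.5 | 98.4 | 1.9 |
| 1.50 | 3.2 | 97.6 | 2.9 |
| 2.50 | 5.0 | 94.1 | 5.0 |
| 4.00 | 8.4 | 91.6 | 7.4 |
| 6.00 | 11.8 | 87.8 | 11.7 |

(standard deviation of a reading: 0.3 percentage points)

- for target the idle adduct is counted in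

- the target in the flask at 20 min, as a percentage of the substrate charged
- the substrate in the flask at 20 min, as a percentage of the substrate charged
- the idle adduct in the flask at 20 min, as a percentage of the substrate charged

Two chemists dispute this flask. Both take the adduct to be target holding a second reagent, so each substrate turned over costs two reagents, and with reagent charged at twice the substrate the two shares fall together.

The first chemist lets substrate and reagent both enter the rate, so it eases steeply. This chemist's decay leaves 69% of the substrate at 20 min. The forecast is a judgement between that decay and a first-order one, in its words “First-order decay gives about 66%, and I take about 68%”: substrate 68% (range 63% to 72%), target 32%, adduct 31.5%.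

The second chemist holds that with 43 µM of catalyst the rate follows reagent and ignores substrate. Her number is 0.0217 min⁻¹: the reagent clock, the fraction of its present amount that reagent loses per minute, a pseudo-first-order constant with the catalyst taken as fixed. It is a reading, taken from the substrate at 6.00 min, and carries that scatter. It leaves 64.8% of the reagent at 20 min, and about as much substrate, which is lower than the forecast.

The flask gives substrate 62.8%, target 36.8% and adduct 33.2%, so the forecast's substrate stands 5.2 percentage points too high. The first chemist's view keeps the span of the dawn run, through whose readings both curves were drawn. At 20 min the flask holds 64.9% of its reagent. The clock's loss of 35.2% of the reagent, as a share of the substrate charge, is 70.4%; taking off the adduct's second reagent leaves 37.1% of substrate turned over, which is 62.9% left.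

    reagent + free catalyst ⇌ catalyst intermediate A (K = 12.0 L mol⁻¹, k = 900 L mol⁻¹ min⁻¹)
    reagent + target ⇌ idle adduct, settled at all times (K = 170 L mol⁻¹)
    substrate + catalyst intermediate B ⇌ catalyst intermediate C (K = 580 L mol⁻¹, k = 11000 L mol⁻¹ min⁻¹)
    substrate + target → side product (k = 0.210 L mol⁻¹ min⁻¹)
    catalyst intermediate A → catalyst intermediate B (k = 64.0 min⁻¹)
    catalyst intermediate C ⇌ free catalyst + target (K = 0.0250 M, k = 7200 min⁻¹)

In the same flask with 0.052 M of reagent, 1.21 equiv, the clock again gives 64.8% of that smaller charge left at 20 min. Computed, 61.5% of the reagent remains, with substrate at 74.4% and adduct at 21.2%.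

The readings stem from a simulated flask for substances that don't exist, noise included.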